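A chemist at the bench counts equivalents: Z is the limiting reagent, at 0.900 equivalents to E, so by that count nearly all of the E should be met. I follow one Z instead and ask for its chances at each fork.

| flask | E | Z | G | remark | time |
|---|---|---|---|---|---|
| spring | 0.50 mM | 0.45 mM | 0.10 mM | run made earlier |  |
| winter | 0.50 mM | 0.45 mM | 0.15 mM | run made earlier |  |
| eta | 0.50 mM | 0.450 mM | 0.100 mM (fed, over 4.0 min) | all else is in the flask from the start; the feed brings no volume worth counting | 5.0 min |
| beta | 0.50 mM | 0.450 mM | 0.100 mM | everything together at the start | 5.0 min |
| gamma | 0.50 mM (fed, over 4.0 min) | 0.450 mM | 0.100 mM | all else is in the flask from the start; the feed brings no volume worth counting | 5.0 min |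

spring run (percent of the E charged)

| time / min | Q / % | L / % |
|---|---|---|
| 0.667 | 23 | 25 |
| 1.33 | 15 | 38 |
| 2.00 | 13 | 49 |
| 3.00 | 11 | 57 |
| 4.00 | 5 | 62 |
| 5.00 | 8 | 66 |

winter run (percent of the E charged)

| time / s | Q / % | L / % |
|---|---|---|
| 12.0 | 27 | 10 |
| 25.0 | 22 | 19 |
| 40.0 | 20 | 25 |
| 50.0 | 19 | 28 |
| 60.0 | 15 | 32 |
| 80.0 | 11 | 35 |
| 90.0 | 11 | 41 |

(scatter of a reading: 1.5 percentage points)

- in percentages every species weighs as the E in it: one L counts as two

1. the flask that comes out highest in share of Q in Q plus L, or "all alike" when all lie within 1.5 percentage points (eta / beta / gamma / all alike)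
2. share of Q in Q plus L at the end, eta
3. share of Q in Q plus L at the end, beta
4. share of Q in Q plus L at the end, gamma

I take it that each Q holds one Z and that each L, which counts as two E, also holds one, so I read a tally of Z spent on E from the readings:

tally = Q + L/2
spring, 5.00 min: 41.0 % of the E charged
winter, 12.0 s: 32.0 %; winter, 90.0 s: 31.5 %

In spring, a Z therefore reaches E with a chance of

tally × c_E / c_Z = 45.6 %

If one G takes one Z, G accounts for up to 22.2 %, which leaves about 32.2 % or more of Z on a third exit that I read as needing neither E nor G. The bench rule stops working here: it counts 0.900 equivalents of Z for E, and the spring tally puts 45.6 % of Z there.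

The two winter tallies agree within scatter, so I read Z's work on E in winter as done by the first reading, and 12.0 s is far shorter than the feed of 4.0 min. This gives my carried quantity, the dose window, the share of a feed that has arrived by the time Z's work is done:

w = 12.0 s / 4.0 min = 5.00 %

A spent Z holds up to two E, so I expect gamma to lose less than 10.0 % of its E. Winter Q falls from 27 % to 15 % by 60.0 s, which is shorter than the 5.0 min of gamma, so I expect the little Q made there to go on to L and the share of gamma to lie lowest. In eta, 5.00 % of the G at most has arrived in the window, so more Z should reach E than in beta, less E should stay to carry Q on to L, and eta should beat beta, whose recipe is that of spring, where the last readings give a share of about 10.8 %.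

The forecast differs from my reckoning on gamma: it gives 11 % for eta, 10.5 % for beta and 21 % for gamma, ranks gamma highest, and reasons “Feeding E keeps Q lower”.

    G + Z → X (k = 1880 M⁻¹ s⁻¹)
    Q ⇌ J (K = 0.416, k = 0.0227 s⁻¹)
    Z → D (k = 0.194 s⁻¹)
    E + Z → Q (k = 661 M⁻¹ s⁻¹)
    E + Q → L (k = 45.0 M⁻¹ s⁻¹)

The flasks give 12.2 % for eta, 7.78 % for beta and 2.60 % for gamma, so eta ranks highest. In gamma, the step from Z to D reaches the midpoint of its turnover at 0.0504 min, far earlier than the end of the 4.0 min feed. At 2.50 min, gamma holds Z at 0 %, and it ends with 97 % of its E, a loss under 10.0 %. The neighbour of gamma with 0.30 mM of E has the same window and also stays under that loss, keeping 97 % of its E.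

(The numbers in the tables were computed with made-up constants, and the scatter is random.)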